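**Plan** (ring atoms numbered as in 2H-chromene: O1, C2, C3, C4, C4a, C5–C8, C8a)

1. Late cuts: the two resorcinol allyl ethers come off last; the C7–prenyl bond is cut by a retro-Claisen to a C8 O-(1,1-dimethylallyl) ether; the Cα–Cβ bond of the dihydrochalcone is cut (conjugate reduction, then aldol) to a chromene-6-carbaldehyde and 2,4-bis(allyloxy)acetophenone.
2. Central cut: C4–C4a and O1–C8a are cut together. The 2H-pyran ring O1–C2(Me)2–C3=C4–C4a–C8a is the oxa-6π valence isomer of an ortho-quinone methide, which is the ring-opened benzoxete from a C4a≡C8a aryne and the C=O of 3-methylbut-2-enal.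
3. Design point: the C8 oxygen lies next to the C–O terminus C8a, and an oxygen there would steer the aldehyde oxygen to C4a. C8 is therefore carried one oxidation level lower, as a pinacol boronate, which directs the oxygen to C8a and is oxidised to the phenol afterwards.
4. Forward order: benzene ring from 3,5-dibromo-4-hydroxybenzaldehyde (steps 1–3); pyran ring fused on (step 4); C8 OH and CHO freed (step 5); tertiary allyl ether (step 7); chain joined by aldol and CuH reduction (steps 9, 10); prenyl by Claisen (step 11); deallylation (step 12).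
5. Stereochemistry: the target has no stereocentre; the only stereo element on the way is the E enone of the chalcone intermediate, set under thermodynamic control and removed by the reduction.

Key step: step 4

**Step 1**
Reactants: 1 3,5-dibromo-4-hydroxybenzaldehyde
Product: 2 2,6-dibromo-4-(1,3-dioxolan-2-yl)phenol
Conditions: ethylene glycol (3 equiv), p-TsOH·H2O (cat.), toluene, reflux, Dean–Stark
Reagents that add atoms: ethylene glycol OCCO
Why: Acid-catalysed acetalisation with azeotropic removal of water masks the aldehyde against n-BuLi in step 2 and against the aryne in step 4; no stereocentre is formed.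

**Step 2**
Reactants: 2 2,6-dibromo-4-(1,3-dioxolan-2-yl)phenol
Product: 6 2-bromo-4-(1,3-dioxolan-2-yl)-6-(trimethylsilyl)phenyl trifluoromethanesulfonate, via aryl silyl ether 3 (not isolated), via aryllithium 4 (not isolated), via lithium phenolate 5 (not isolated)
Conditions: HMDS, THF, 65 °C, then evaporation; n-BuLi (1.05 equiv), THF, −100 to −78 °C; Tf2O, −100 to −78 °C
Reagents that add atoms: hexamethyldisilazane C[Si](C)(C)N[Si](C)(C)C; trifluoromethanesulfonic anhydride O=S(=O)(OS(=O)(=O)C(F)(F)F)C(F)(F)F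
Why: O-silylation, bromine–lithium exchange at one of the two equivalent bromines and a 1,3 O-to-C silyl shift (retro-Brook rearrangement) place silicon ortho to the phenolate, which is triflated in the same pot (the standard one-pot route from ortho-bromophenols to 2-silylaryl triflates), and one equivalent of n-BuLi at low temperature should leave the second bromine for step 3.

**Step 3**
Reactants: 6 2-bromo-4-(1,3-dioxolan-2-yl)-6-(trimethylsilyl)phenyl trifluoromethanesulfonate
Product: 7 4-(1,3-dioxolan-2-yl)-2-(4,4,5,5-tetramethyl-1,3,2-dioxaborolan-2-yl)-6-(trimethylsilyl)phenyl trifluoromethanesulfonate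
Conditions: B2pin2, PdCl2(dppf) (cat.), KOAc, 1,4-dioxane, 80 °C
Reagents that add atoms: bis(pinacolato)diboron CC1(C)OB(OC1(C)C)B1OC(C)(C)C(C)(C)O1
Why: Miyaura borylation, in which zerovalent palladium with dppf should insert into the C–Br bond in preference to the doubly ortho-substituted C–OTf bond, while KOAc is too weak a base to start a Suzuki coupling or to remove the silyl group.

**Step 4**
Reactants: 7 4-(1,3-dioxolan-2-yl)-2-(4,4,5,5-tetramethyl-1,3,2-dioxaborolan-2-yl)-6-(trimethylsilyl)phenyl trifluoromethanesulfonate; 8 3-methylbut-2-enal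
Product: 12 2-[6-(1,3-dioxolan-2-yl)-2,2-dimethyl-2H-chromen-8-yl]-4,4,5,5-tetramethyl-1,3,2-dioxaborolane, via 3-boryl aryne 9 (not isolated), via benzoxete 10 (not isolated), via ortho-quinone methide 11 (not isolated)
Conditions: 8 (4 equiv), CsF (3 equiv), MeCN, rt to 50 °C
Reagents that add atoms: none
Why: Fluoride attacks the silicon of 7 and triflate leaves to give aryne 9; the carbonyl oxygen of 8 adds to C8a and the aryl anion at C4a closes on the oxocarbenium carbon (4-exo-trig) to benzoxete 10, a formal [2+2] that makes C4–C4a and O1–C8a in one event. Strain-driven 4π ring opening of 10 gives ortho-quinone methide 11, and a disrotatory oxa-6π electrocyclisation (6-endo closure of the oxygen on the CMe2 terminus) builds the pyran ring and restores the benzene ring. The closest known reaction type is the annulation of arynes from 2-silylaryl triflates with α,β-unsaturated aldehydes to 2H-chromenes. No stereocentre arises because C2 carries two methyl groups. The step needs the oxygen to add at C8a and not at C4a: the σ-donating boronate on C8 distorts the aryne so that the adjacent C8a is the more electrophilic terminus (ortho addition, as known for 3-boryl and 3-silyl arynes with amines), the C6 acetal carbon para to C8a acts weakly in the same sense, and an oxygen substituent on C8 would have directed the other way. Chemoselectivity rests on the acetal, which keeps the benzaldehyde from competing with 8, and on the silicon being far more fluorophilic than the hindered boronate, so that only the C4a≡C8a aryne forms.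

**Step 5**
Reactants: 12 2-[6-(1,3-dioxolan-2-yl)-2,2-dimethyl-2H-chromen-8-yl]-4,4,5,5-tetramethyl-1,3,2-dioxaborolane
Product: 14 8-hydroxy-2,2-dimethyl-2H-chromene-6-carbaldehyde, via chromen-8-ol acetal 13 (not isolated)
Conditions: 30% aq. H2O2, NaOH, THF, 0 °C; aq. Na2S2O3; then 1 M HCl, THF, rt
Reagents that add atoms: hydrogen peroxide OO; water O
Why: Boronate oxidation (hydroperoxide adds to boron and the aryl group shifts from boron to oxygen) should outrun any reaction of the electron-rich chromene alkene while the aldehyde is still masked, and after the excess peroxide is reduced, acetal hydrolysis in dilute acid frees the aldehyde.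

**Step 6**
Reactants: 15 2-methylbut-3-en-2-ol
Product: 16 methyl 2-methylbut-3-en-2-yl carbonate
Conditions: n-BuLi, THF, −78 °C; ClCO2Me, −78 °C to rt
Reagents that add atoms: methyl chloroformate COC(Cl)=O
Why: Acylation of the lithium alkoxide of the tertiary allylic alcohol with the chloroformate gives the mixed carbonate that serves as the π-allyl precursor in step 7.

**Step 7**
Reactants: 14 8-hydroxy-2,2-dimethyl-2H-chromene-6-carbaldehyde; 16 methyl 2-methylbut-3-en-2-yl carbonate
Product: 17 2,2-dimethyl-8-[(2-methylbut-3-en-2-yl)oxy]-2H-chromene-6-carbaldehyde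
Conditions: Pd(PPh3)4 (cat.), THF, 0 °C
Reagents that add atoms: none
Why: Tsuji–Trost O-allylation, in which zerovalent palladium ionises 16 with loss of CO2 and methoxide, the methoxide deprotonates the phenol, and the phenoxide attacks the 1,1-dimethyl-π-allyl complex at its more substituted terminus under kinetic control at low temperature to give the tertiary ether.

**Step 8**
Reactants: 18 1-(2,4-dihydroxyphenyl)ethan-1-one
Product: 19 1-[2,4-bis(prop-2-en-1-yloxy)phenyl]ethan-1-one
Conditions: allyl bromide (2.5 equiv), K2CO3, DMF, 60 °C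
Reagents that add atoms: allyl bromide C=CCBr
Why: Williamson etherification, in which excess allyl bromide in DMF should alkylate the hydrogen-bonded 2-hydroxyl as well as the 4-hydroxyl.

**Step 9**
Reactants: 17 2,2-dimethyl-8-[(2-methylbut-3-en-2-yl)oxy]-2H-chromene-6-carbaldehyde; 19 1-[2,4-bis(prop-2-en-1-yloxy)phenyl]ethan-1-one
Product: 20 (2E)-1-[2,4-bis(prop-2-en-1-yloxy)phenyl]-3-{2,2-dimethyl-8-[(2-methylbut-3-en-2-yl)oxy]-2H-chromen-6-yl}prop-2-en-1-one
Conditions: KOH, EtOH, rt
Reagents that add atoms: none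
Why: Claisen–Schmidt condensation, in which the enolate of 19 adds to the non-enolisable aldehyde 17 and E1cB loss of water gives the conjugated enone with the thermodynamically preferred E geometry.

**Step 10**
Reactants: 20 (2E)-1-[2,4-bis(prop-2-en-1-yloxy)phenyl]-3-{2,2-dimethyl-8-[(2-methylbut-3-en-2-yl)oxy]-2H-chromen-6-yl}prop-2-en-1-one
Product: 21 1-[2,4-bis(prop-2-en-1-yloxy)phenyl]-3-{2,2-dimethyl-8-[(2-methylbut-3-en-2-yl)oxy]-2H-chromen-6-yl}propan-1-one
Conditions: [(Ph3P)CuH]6 (cat.), PhMe2SiH, t-BuOH, toluene, rt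
Reagents that add atoms: none
Why: CuH conjugate reduction, in which the phosphine-ligated monovalent copper hydride delivers hydride only to the β-carbon of the enone and t-BuOH protonates the copper enolate, while the terminal alkenes, the chromene alkene and the allyl ethers are not substrates for it.

**Step 11**
Reactants: 21 1-[2,4-bis(prop-2-en-1-yloxy)phenyl]-3-{2,2-dimethyl-8-[(2-methylbut-3-en-2-yl)oxy]-2H-chromen-6-yl}propan-1-one
Product: 22 1-[2,4-bis(prop-2-en-1-yloxy)phenyl]-3-[8-hydroxy-2,2-dimethyl-7-(3-methylbut-2-en-1-yl)-2H-chromen-6-yl]propan-1-one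
Conditions: toluene, 110 °C, sealed tube
Reagents that add atoms: none
Why: Aromatic Claisen rearrangement, in which the [3,3] shift of the 1,1-dimethylallyl aryl ether carries the allyl terminus to C7, the only free ortho position of the C8 oxygen, and tautomerisation gives the prenyl phenol, at a temperature well below what the primary allyl ethers need.

**Step 12**
Reactants: 22 1-[2,4-bis(prop-2-en-1-yloxy)phenyl]-3-[8-hydroxy-2,2-dimethyl-7-(3-methylbut-2-en-1-yl)-2H-chromen-6-yl]propan-1-one
Product: 23 1-(2,4-dihydroxyphenyl)-3-[8-hydroxy-2,2-dimethyl-7-(3-methylbut-2-en-1-yl)-2H-chromen-6-yl]propan-1-one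
Conditions: Pd(PPh3)4 (cat.), morpholine, THF, rt
Reagents that add atoms: none
Why: Tsuji–Trost deallylation, in which zerovalent palladium ionises only the two allyl aryl ethers and morpholine traps the π-allyl cation, while the prenyl group, the chromene and the ketone carry no allylic leaving group and should stay intact.

**Compound list**

1 | 3,5-dibromo-4-hydroxybenzaldehyde | O=Cc1cc(Br)c(O)c(Br)c1 | starting material
2 | 2,6-dibromo-4-(1,3-dioxolan-2-yl)phenol | Oc1c(Br)cc(cc1Br)C1OCCO1 | intermediate
3 | [2,6-dibromo-4-(1,3-dioxolan-2-yl)phenoxy]trimethylsilane (aryl silyl ether) | C[Si](C)(C)Oc1c(Br)cc(cc1Br)C1OCCO1 | intermediate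
4 | {3-bromo-5-(1,3-dioxolan-2-yl)-2-[(trimethylsilyl)oxy]phenyl}lithium (aryllithium) | [Li]c1cc(cc(Br)c1O[Si](C)(C)C)C1OCCO1 | intermediate
5 | lithium 2-bromo-4-(1,3-dioxolan-2-yl)-6-(trimethylsilyl)phenolate | [Li+].[O-]c1c(Br)cc(cc1[Si](C)(C)C)C1OCCO1 | intermediate
6 | 2-bromo-4-(1,3-dioxolan-2-yl)-6-(trimethylsilyl)phenyl trifluoromethanesulfonate | C[Si](C)(C)c1cc(cc(Br)c1OS(=O)(=O)C(F)(F)F)C1OCCO1 | intermediate
7 | 4-(1,3-dioxolan-2-yl)-2-(4,4,5,5-tetramethyl-1,3,2-dioxaborolan-2-yl)-6-(trimethylsilyl)phenyl trifluoromethanesulfonate | C[Si](C)(C)c1cc(cc(B2OC(C)(C)C(C)(C)O2)c1OS(=O)(=O)C(F)(F)F)C1OCCO1 | intermediate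
8 | 3-methylbut-2-enal | CC(C)=CC=O | starting material
9 | 2-[5-(1,3-dioxolan-2-yl)-2,3-didehydrophenyl]-4,4,5,5-tetramethyl-1,3,2-dioxaborolane (3-boryl aryne, triple bond C4a≡C8a) | CC1(C)OB(OC1(C)C)C1=CC(C2OCCO2)=CC#C1 | intermediate
10 | 2-[4-(1,3-dioxolan-2-yl)-2-(2-methylprop-1-en-1-yl)-2H-benzo[b]oxet-6-yl]-4,4,5,5-tetramethyl-1,3,2-dioxaborolane (benzoxete) | CC(C)=CC1Oc2c(B3OC(C)(C)C(C)(C)O3)cc(C3OCCO3)cc12 | intermediate
11 | (6Z)-4-(1,3-dioxolan-2-yl)-6-(3-methylbut-2-en-1-ylidene)-2-(4,4,5,5-tetramethyl-1,3,2-dioxaborolan-2-yl)cyclohexa-2,4-dien-1-one (ortho-quinone methide, dienyl chain syn to C=O) | CC(C)=C/C=C1/C=C(C2OCCO2)C=C(B2OC(C)(C)C(C)(C)O2)C1=O | intermediate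
12 | 2-[6-(1,3-dioxolan-2-yl)-2,2-dimethyl-2H-chromen-8-yl]-4,4,5,5-tetramethyl-1,3,2-dioxaborolane | CC1(C)C=Cc2cc(cc(B3OC(C)(C)C(C)(C)O3)c2O1)C1OCCO1 | intermediate
13 | 6-(1,3-dioxolan-2-yl)-2,2-dimethyl-2H-chromen-8-ol | CC1(C)C=Cc2cc(cc(O)c2O1)C1OCCO1 | intermediate
14 | 8-hydroxy-2,2-dimethyl-2H-chromene-6-carbaldehyde | CC1(C)C=Cc2cc(C=O)cc(O)c2O1 | intermediate
15 | 2-methylbut-3-en-2-ol | CC(C)(O)C=C | starting material
16 | methyl 2-methylbut-3-en-2-yl carbonate | COC(=O)OC(C)(C)C=C | intermediate
17 | 2,2-dimethyl-8-[(2-methylbut-3-en-2-yl)oxy]-2H-chromene-6-carbaldehyde | CC1(C)C=Cc2cc(C=O)cc(OC(C)(C)C=C)c2O1 | intermediate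
18 | 1-(2,4-dihydroxyphenyl)ethan-1-one | CC(=O)c1ccc(O)cc1O | starting material
19 | 1-[2,4-bis(prop-2-en-1-yloxy)phenyl]ethan-1-one | CC(=O)c1ccc(OCC=C)cc1OCC=C | intermediate
20 | (2E)-1-[2,4-bis(prop-2-en-1-yloxy)phenyl]-3-{2,2-dimethyl-8-[(2-methylbut-3-en-2-yl)oxy]-2H-chromen-6-yl}prop-2-en-1-one | C=CCOc1ccc(c(OCC=C)c1)C(=O)/C=C/c1cc2C=CC(C)(C)Oc2c(OC(C)(C)C=C)c1 | intermediate
21 | 1-[2,4-bis(prop-2-en-1-yloxy)phenyl]-3-{2,2-dimethyl-8-[(2-methylbut-3-en-2-yl)oxy]-2H-chromen-6-yl}propan-1-one | C=CCOc1ccc(c(OCC=C)c1)C(=O)CCc1cc2C=CC(C)(C)Oc2c(OC(C)(C)C=C)c1 | intermediate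
22 | 1-[2,4-bis(prop-2-en-1-yloxy)phenyl]-3-[8-hydroxy-2,2-dimethyl-7-(3-methylbut-2-en-1-yl)-2H-chromen-6-yl]propan-1-one | C=CCOc1ccc(c(OCC=C)c1)C(=O)CCc1cc2C=CC(C)(C)Oc2c(O)c1CC=C(C)C | intermediate
23 | 1-(2,4-dihydroxyphenyl)-3-[8-hydroxy-2,2-dimethyl-7-(3-methylbut-2-en-1-yl)-2H-chromen-6-yl]propan-1-one (CNP0290651.0) | CC(C)=CCc1c(CCC(=O)c2ccc(O)cc2O)cc2c(c1O)OC(C)(C)C=C2 | target

**Step count**

Total steps: 12. Longest linear sequence: 10 steps (1, 2, 3, 4, 5, 7, 9, 10, 11, 12); steps 6 and 8 prepare the two side fragments.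

**Steps most likely to fail**

Step 4. The carbonyl oxygen may add at the wrong aryne terminus if the boronate directs less strongly than expected, and fluoride binding at boron may divert the aryne or cause protodeboronation. The fallback sets out from 2 and returns at 12, and it fixes the regiochemistry by using the phenol oxygen of 2 as the ring oxygen. Compound 2 is treated with n-BuLi (2.1 equiv, THF, −78 °C; O-deprotonation, then exchange of one bromine) and the aryllithium is alkylated with prenyl bromide to give 2-bromo-4-(1,3-dioxolan-2-yl)-6-(3-methylbut-2-en-1-yl)phenol F1. Oxidative cyclisation of the ortho-prenyl phenol with DDQ (toluene, 80 °C) gives 8-bromo-6-(1,3-dioxolan-2-yl)-2,2-dimethyl-2H-chromene F2. Miyaura borylation of F2 (B2pin2, PdCl2(dppf), KOAc, dioxane, 80 °C) gives 12.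

Step 3. Oxidative addition may take place at the C–OTf bond, or the base may strip the silyl group and release the aryne early. The fallback sets out from 2 and returns at 7, and it brings in boron by a polar route before the triflate exists. Silylation, single bromine–lithium exchange and retro-Brook shift are run as in step 2 (through 3, 4 and 5) but quenched with aqueous NH4Cl to give 2-bromo-4-(1,3-dioxolan-2-yl)-6-(trimethylsilyl)phenol F3. F3 is deprotonated and its remaining bromine exchanged (n-BuLi, 2.2 equiv, THF, −78 °C), and the aryllithium is trapped with 2-isopropoxy-4,4,5,5-tetramethyl-1,3,2-dioxaborolane to give 4-(1,3-dioxolan-2-yl)-2-(4,4,5,5-tetramethyl-1,3,2-dioxaborolan-2-yl)-6-(trimethylsilyl)phenol F4. Triflation of F4 (Tf2O, pyridine, CH2Cl2, 0 °C) gives 7.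

Step 11. On heating, the tertiary allylic ether may ionise and lose the C5 unit, the allyl group may travel on to the para position C5 by a Claisen–Cope sequence, or the primary allyl ethers may begin to rearrange. The fallback sets out from 14 and returns at 22, and it places the prenyl group by direct C-alkylation instead of a sigmatropic shift. The sodium phenoxide of 14 (NaH, toluene, rt) is alkylated at the ortho carbon with prenyl bromide (tight ion pair in a non-polar solvent) to give 8-hydroxy-2,2-dimethyl-7-(3-methylbut-2-en-1-yl)-2H-chromene-6-carbaldehyde F5. Claisen–Schmidt condensation of F5 with 19 (KOH, EtOH, rt) gives (2E)-1-[2,4-bis(prop-2-en-1-yloxy)phenyl]-3-[8-hydroxy-2,2-dimethyl-7-(3-methylbut-2-en-1-yl)-2H-chromen-6-yl]prop-2-en-1-one F6. CuH conjugate reduction of F6 as in step 10 gives 22.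

**Further compounds**

F1 | step 4 | 2-bromo-4-(1,3-dioxolan-2-yl)-6-(3-methylbut-2-en-1-yl)phenol | Oc1c(Br)cc(cc1CC=C(C)C)C1OCCO1
F2 | step 4 | 8-bromo-6-(1,3-dioxolan-2-yl)-2,2-dimethyl-2H-chromene | CC1(C)C=Cc2cc(cc(Br)c2O1)C1OCCO1
F3 | step 3 | 2-bromo-4-(1,3-dioxolan-2-yl)-6-(trimethylsilyl)phenol | Oc1c(Br)cc(cc1[Si](C)(C)C)C1OCCO1
F4 | step 3 | 4-(1,3-dioxolan-2-yl)-2-(4,4,5,5-tetramethyl-1,3,2-dioxaborolan-2-yl)-6-(trimethylsilyl)phenol | Oc1c(cc(cc1[Si](C)(C)C)C1OCCO1)B1OC(C)(C)C(C)(C)O1
F5 | step 11 | 8-hydroxy-2,2-dimethyl-7-(3-methylbut-2-en-1-yl)-2H-chromene-6-carbaldehyde | CC(C)=CCc1c(C=O)cc2C=CC(C)(C)Oc2c1O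
F6 | step 11 | (2E)-1-[2,4-bis(prop-2-en-1-yloxy)phenyl]-3-[8-hydroxy-2,2-dimethyl-7-(3-methylbut-2-en-1-yl)-2H-chromen-6-yl]prop-2-en-1-one | C=CCOc1ccc(c(OCC=C)c1)C(=O)/C=C/c1cc2C=CC(C)(C)Oc2c(O)c1CC=C(C)C
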